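**Retrosynthetic overview** (labdane numbering; β is the face of the C20 methyl on C10)
1. Target 27 ⇒ C19 acetate from the silyl ether; 13E enoate from the Z-enol phosphate of β-keto ester 23 with Me2CuLi; C11–C12 from allylic bromide 21 and the dianion of methyl acetoacetate 22.
2. 21 ⇒ C8=C9 enoate 19 ⇒ 9α-bromo ester 18 (E2) ⇒ saturated ester 17 ⇒ Δ5 ester 16 (ester-directed hydrogenation gives the trans ring fusion).
3. Key disconnection: the route rests on quaternary C10, the ring A/ring B fusion atom, being bonded to C9, which carries C11. A δ-lactone (12) that holds O–C6 and C11–C9 in one ring on a ring-A cyclohexenyl carbinol closes ring B and makes C9–C10 by a [3,3] shift of its silyl ketene acetal, with the 6S carbinol fixing C10.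
4. 12 ⇒ ring-A enal 7 by allylboration (sets C6), acrylate ring-closing metathesis and anti methyl cuprate addition (sets the C8 methyl trans to the C6 substituent, exo in the boat).
5. Ring A is bought as 2-methylcyclohexanone and C4 is set by catalytic asymmetric hydroxymethylation; ring order: A (purchased), then B (step 11).

Key step: step 11

Assumption: the antipode of the chiral bipyridine ligand used in step 2 is taken to be the one that delivers the (R)-ketone 3; nothing else in the route depends on the sense of that catalyst.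

**Step 1**
Reactants: 1 2-methylcyclohexanone
Product: 2 2-methyl-1-(trimethylsilyloxy)cyclohex-1-ene
Conditions: TMSCl, Et3N, DMF, 130 °C; fractional distillation
Reagents that add atoms: chlorotrimethylsilane, C[Si](C)(C)Cl
Why: Thermodynamic enol silylation under equilibrating conditions should favour the tetrasubstituted enol ether, the minor trisubstituted isomer being removed by distillation; the product is achiral.

**Step 2**
Reactants: 2 2-methyl-1-(trimethylsilyloxy)cyclohex-1-ene
Product: 3 (2R)-2-(hydroxymethyl)-2-methylcyclohexan-1-one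
Conditions: aq. HCHO, Sc(OTf)3 (10 mol %), chiral 6,6'-bis(1-hydroxy-2,2-dimethylpropyl)-2,2'-bipyridine (12 mol %), DME–H2O, −20 °C
Reagents that add atoms: formaldehyde, C=O
Why: Catalytic asymmetric Mukaiyama-type aldol (hydroxymethylation) in which the achiral enol ether is attacked on one face inside the chiral bipyridine–Sc(OTf)3 complex, so quaternary C4 is set by the catalyst alone.

**Step 3**
Reactants: 3 (2R)-2-(hydroxymethyl)-2-methylcyclohexan-1-one
Product: 4 (2R)-2-[(tert-butyldimethylsilyloxy)methyl]-2-methylcyclohexan-1-one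
Conditions: TBSCl, imidazole, DMF, 23 °C
Reagents that add atoms: tert-butyldimethylsilyl chloride, CC(C)(C)[Si](C)(C)Cl
Why: Imidazole-mediated silyl ether formation on the primary alcohol is mild enough to avoid retro-aldol loss of formaldehyde and leaves C4 untouched.

**Step 4**
Reactants: 4 (2R)-2-[(tert-butyldimethylsilyloxy)methyl]-2-methylcyclohexan-1-one
Product: 5 (2R)-2-[(tert-butyldimethylsilyloxy)methyl]-2,6-dimethylcyclohexan-1-one (both C6 epimers)
Conditions: LDA, THF, −78 °C; MeI, −78 → 0 °C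
Reagents that add atoms: iodomethane, CI
Why: Kinetic enolate alkylation can occur only at the one enolisable α-carbon (the future C10); the new centre forms as both epimers, which is immaterial because it becomes sp2 in step 5.

**Step 5**
Reactants: 5 (2R)-2-[(tert-butyldimethylsilyloxy)methyl]-2,6-dimethylcyclohexan-1-one
Product: 6 (6R)-6-[(tert-butyldimethylsilyloxy)methyl]-2,6-dimethylcyclohex-1-en-1-yl trifluoromethanesulfonate
Conditions: LDA, THF, −78 → 0 °C; PhNTf2, 0 → 23 °C
Reagents that add atoms: N-phenylbis(trifluoromethanesulfonimide), O=S(=O)(N(c1ccccc1)S(=O)(=O)C(F)(F)F)C(F)(F)F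
Why: Enolate O-sulfonylation (enol triflate formation) is regiochemically unambiguous because only one α-hydrogen remains, giving the tetrasubstituted C5=C10 triflate and erasing the epimer mixture.

**Step 6**
Reactants: 6 (6R)-6-[(tert-butyldimethylsilyloxy)methyl]-2,6-dimethylcyclohex-1-en-1-yl trifluoromethanesulfonate
Product: 7 (6S)-6-[(tert-butyldimethylsilyloxy)methyl]-2,6-dimethylcyclohex-1-ene-1-carbaldehyde
Conditions: CO (1 atm), Et3SiH, Pd(OAc)2 (5 mol %), dppp (5 mol %), Et3N, DMF, 70 °C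
Reagents that add atoms: carbon monoxide, [C-]#[O+]
Why: Palladium-catalysed reductive carbonylation (formylation) of the enol triflate by oxidative addition, CO insertion and hydride transfer from the silane should give the enal; C4 is unaffected (its descriptor changes only by priority).

**Step 7**
Reactants: 7 (6S)-6-[(tert-butyldimethylsilyloxy)methyl]-2,6-dimethylcyclohex-1-ene-1-carbaldehyde
Product: 8 (1S)-1-{(6S)-6-[(tert-butyldimethylsilyloxy)methyl]-2,6-dimethylcyclohex-1-en-1-yl}but-3-en-1-ol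
Conditions: (−)-Ipc2B(allyl), Et2O, −78 → 23 °C; then 3 M NaOH, 30 % H2O2, 0 → 23 °C
Reagents that add atoms: (−)-B-allyldiisopinocampheylborane (isopinocampheyl groups from (+)-α-pinene), C=CCB(C1CC2CC(C1C)C2(C)C)C1CC2CC(C1C)C2(C)C
Why: Asymmetric allylboration through a closed chair transition state sets the C6 carbinol under reagent control, the (−)-reagent being the antipode that by its usual sense should deliver the 1S alcohol.

**Step 8**
Reactants: 8 (1S)-1-{(6S)-6-[(tert-butyldimethylsilyloxy)methyl]-2,6-dimethylcyclohex-1-en-1-yl}but-3-en-1-ol; 9 acryloyl chloride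
Product: 10 (1S)-1-{(6S)-6-[(tert-butyldimethylsilyloxy)methyl]-2,6-dimethylcyclohex-1-en-1-yl}but-3-en-1-yl prop-2-enoate
Conditions: Et3N, DMAP (cat.), CH2Cl2, 0 °C
Reagents that add atoms: none
Why: DMAP-catalysed O-acylation of the hindered secondary allylic alcohol should give the acrylate with retention at C6.

**Step 9**
Reactants: 10 (1S)-1-{(6S)-6-[(tert-butyldimethylsilyloxy)methyl]-2,6-dimethylcyclohex-1-en-1-yl}but-3-en-1-yl prop-2-enoate
Product: 11 (6S)-6-{(6S)-6-[(tert-butyldimethylsilyloxy)methyl]-2,6-dimethylcyclohex-1-en-1-yl}-5,6-dihydro-2H-pyran-2-one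
Conditions: second-generation Grubbs catalyst (H2IMes)(PCy3)Cl2Ru=CHPh (5 mol %), CH2Cl2 (5 mM), 40 °C
Reagents that add atoms: none
Why: Ring-closing metathesis between the acrylate and the terminal olefin closes the six-membered unsaturated lactone, the tetrasubstituted ring-A olefin being inert to the catalyst.

**Step 10**
Reactants: 11 (6S)-6-{(6S)-6-[(tert-butyldimethylsilyloxy)methyl]-2,6-dimethylcyclohex-1-en-1-yl}-5,6-dihydro-2H-pyran-2-one
Product: 12 (4R,6S)-4-methyl-6-{(6S)-6-[(tert-butyldimethylsilyloxy)methyl]-2,6-dimethylcyclohex-1-en-1-yl}tetrahydro-2H-pyran-2-one (4-methyl trans to the 6-substituent)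
Conditions: CuI, MeLi (2 equiv), Et2O, 0 °C; then 11, −78 → −30 °C; aq. NH4Cl
Reagents that add atoms: lithium dimethylcuprate, [Li+].C[Cu-]C
Why: Cuprate conjugate addition to the unsaturated δ-lactone by axial attack on the half-chair with the bulky C6 group pseudo-equatorial should bring the methyl in anti to it, setting C8 trans by substrate control.

**Step 11**
Reactants: 12 (4R,6S)-4-methyl-6-{(6S)-6-[(tert-butyldimethylsilyloxy)methyl]-2,6-dimethylcyclohex-1-en-1-yl}tetrahydro-2H-pyran-2-one
Product: 15 (1R,2R,5S,8aR)-5-[(tert-butyldimethylsilyloxy)methyl]-2,5,8a-trimethyl-1,2,3,5,6,7,8,8a-octahydronaphthalene-1-carboxylic acid, via cyclic silyl ketene acetal 13 (not isolated), via TBS ester 14 (not isolated)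
Conditions: LDA, TBSCl, THF–DMPU, −78 → 23 °C; PhMe, 105 °C; then 5 % aq. citric acid, THF, 23 °C
Reagents that add atoms: tert-butyldimethylsilyl chloride, CC(C)(C)[Si](C)(C)Cl (its silyl group is carried by 13 and 14 and lost on work-up)
Why: LDA/TBSCl converts the lactone into its cyclic silyl ketene acetal 13, in which C9=C11–O–C6–C5=C10 is a 1,5-diene tied by the C7–C8 tether, and heating triggers a [3,3]-sigmatropic shift that forms C9–C10, breaks C6–O and moves the ring-A olefin to C5=C6, the silyl ester 14 being the thermodynamic sink. The closest known reaction is the Ireland–Claisen rearrangement of alkenyl-substituted lactones to cycloalkene carboxylic acids, applied here to a tetrasubstituted cyclohexenyl olefin. Ring B (C5–C10) closes through the pericyclic bond formation itself, in the bicyclo[2.2.2]-like boat that the two-carbon tether enforces with the cyclohexenyl group axial on C6. C10 is set by suprafacial transfer from the 6S carbinol (C9 bonds to the ring-A face from which C6–O departs, the α face, anti to the C4 CH2OTBS), C9 is set by the boat (CO2H α, trans to C20), and C8 is carried through unchanged. The step needs complete face selectivity at C10 and a reachable boat: the first is fixed by C6, and the second is helped by the trans C8 methyl, which lies on the exo face of the boat away from the C20 methyl that swings over C8–C9. The hazards are congestion at the olefin next to quaternary C4 and self-condensation of the lactone enolate, hence in situ silylation and prolonged heating.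

**Step 12**
Reactants: 15 (1R,2R,5S,8aR)-5-[(tert-butyldimethylsilyloxy)methyl]-2,5,8a-trimethyl-1,2,3,5,6,7,8,8a-octahydronaphthalene-1-carboxylic acid
Product: 16 methyl (1R,2R,5S,8aR)-5-[(tert-butyldimethylsilyloxy)methyl]-2,5,8a-trimethyl-1,2,3,5,6,7,8,8a-octahydronaphthalene-1-carboxylate
Conditions: MeI, K2CO3, DMF, 23 °C
Reagents that add atoms: iodomethane, CI
Why: Carboxylate O-alkylation (SN2 on MeI) is insensitive to the hindrance around the acid and should give the methyl ester without change at C9.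

**Step 13**
Reactants: 16 methyl (1R,2R,5S,8aR)-5-[(tert-butyldimethylsilyloxy)methyl]-2,5,8a-trimethyl-1,2,3,5,6,7,8,8a-octahydronaphthalene-1-carboxylate
Product: 17 methyl (1R,2R,4aR,5S,8aS)-5-[(tert-butyldimethylsilyloxy)methyl]-2,5,8a-trimethyldecahydronaphthalene-1-carboxylate
Conditions: H2 (4 atm), [Ir(cod)(PCy3)(py)]PF6 (5 mol %), CH2Cl2, 23 °C
Reagents that add atoms: none
Why: Carbonyl-directed homogeneous hydrogenation, in which the axial 9α ester binds the cationic iridium and delivers H2 to the α face of C5=C6 while the β face is screened by the axial C10 methyl and C4 CH2OTBS, should set C5 as 5α-H (trans-decalin).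

**Step 14**
Reactants: 17 methyl (1R,2R,4aR,5S,8aS)-5-[(tert-butyldimethylsilyloxy)methyl]-2,5,8a-trimethyldecahydronaphthalene-1-carboxylate
Product: 18 methyl (1R,2R,4aS,5S,8aS)-1-bromo-5-[(tert-butyldimethylsilyloxy)methyl]-2,5,8a-trimethyldecahydronaphthalene-1-carboxylate (9α-Br axial)
Conditions: LDA, THF, −78 → 0 °C; BrCCl2CCl2Br, −78 °C
Reagents that add atoms: 1,2-dibromo-1,1,2,2-tetrachloroethane, BrC(Cl)(Cl)C(Cl)(Cl)Br
Why: Ester enolate α-bromination, in which LDA removes the only α-hydrogen (H9) and the bromine donor is expected to be attacked on the α (axial) face, anti to the adjacent axial C10 methyl, giving the 9α-bromide antiperiplanar to the axial 8β-H.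

**Step 15**
Reactants: 18 methyl (1R,2R,4aS,5S,8aS)-1-bromo-5-[(tert-butyldimethylsilyloxy)methyl]-2,5,8a-trimethyldecahydronaphthalene-1-carboxylate
Product: 19 methyl (4aR,5S,8aS)-5-[(tert-butyldimethylsilyloxy)methyl]-2,5,8a-trimethyl-3,4,4a,5,6,7,8,8a-octahydronaphthalene-1-carboxylate
Conditions: DBU, PhMe, 90 °C
Reagents that add atoms: none
Why: E2 dehydrobromination through the trans-diaxial 9α-Br/8β-H pair can only go towards C8 (C10 is quaternary), giving the tetrasubstituted C8=C9 enoate and removing the C8 and C9 centres.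

**Step 16**
Reactants: 19 methyl (4aR,5S,8aS)-5-[(tert-butyldimethylsilyloxy)methyl]-2,5,8a-trimethyl-3,4,4a,5,6,7,8,8a-octahydronaphthalene-1-carboxylate
Product: 20 {(4aR,5S,8aS)-5-[(tert-butyldimethylsilyloxy)methyl]-2,5,8a-trimethyl-3,4,4a,5,6,7,8,8a-octahydronaphthalen-1-yl}methanol
Conditions: DIBAL-H, CH2Cl2, −78 → 0 °C; aq. Rochelle salt
Reagents that add atoms: none
Why: Hydride 1,2-reduction of the hindered enoate with DIBAL-H should give the C11 allylic alcohol without touching the silyl ether.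

**Step 17**
Reactants: 20 {(4aR,5S,8aS)-5-[(tert-butyldimethylsilyloxy)methyl]-2,5,8a-trimethyl-3,4,4a,5,6,7,8,8a-octahydronaphthalen-1-yl}methanol
Product: 21 (4aR,5S,8aS)-1-(bromomethyl)-5-[(tert-butyldimethylsilyloxy)methyl]-2,5,8a-trimethyl-3,4,4a,5,6,7,8,8a-octahydronaphthalene
Conditions: CBr4, PPh3, CH2Cl2, 0 °C
Reagents that add atoms: tetrabromomethane, BrC(Br)(Br)Br
Why: Appel bromination converts the primary allylic alcohol into the bromide under neutral conditions, attack at the tetrasubstituted C8 (allylic transposition) being sterically disfavoured.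

**Step 18**
Reactants: 21 (4aR,5S,8aS)-1-(bromomethyl)-5-[(tert-butyldimethylsilyloxy)methyl]-2,5,8a-trimethyl-3,4,4a,5,6,7,8,8a-octahydronaphthalene; 22 methyl acetoacetate
Product: 23 methyl 5-{(4aR,5S,8aS)-5-[(tert-butyldimethylsilyloxy)methyl]-2,5,8a-trimethyl-3,4,4a,5,6,7,8,8a-octahydronaphthalen-1-yl}-3-oxopentanoate
Conditions: 22, NaH, THF, 0 °C; n-BuLi, 0 °C; then 21, 0 → 23 °C; aq. NH4Cl
Reagents that add atoms: none
Why: Alkylation of the acetoacetate dianion at its terminal carbon by SN2 on the primary allylic bromide forms C11–C12 and brings in C12–C15 as the β-keto ester.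

**Step 19**
Reactants: 23 methyl 5-{(4aR,5S,8aS)-5-[(tert-butyldimethylsilyloxy)methyl]-2,5,8a-trimethyl-3,4,4a,5,6,7,8,8a-octahydronaphthalen-1-yl}-3-oxopentanoate
Product: 24 methyl (2Z)-3-[(diethoxyphosphoryl)oxy]-5-{(4aR,5S,8aS)-5-[(tert-butyldimethylsilyloxy)methyl]-2,5,8a-trimethyl-3,4,4a,5,6,7,8,8a-octahydronaphthalen-1-yl}pent-2-enoate
Conditions: NaH, Et2O, 0 °C; ClP(O)(OEt)2, 0 → 23 °C
Reagents that add atoms: diethyl chlorophosphate, CCOP(=O)(Cl)OCC
Why: O-Phosphorylation of the chelated sodium enolate of the β-keto ester should give the enol phosphate with phosphate and ester cis (Z), which fixes the olefin geometry for step 20.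

**Step 20**
Reactants: 24 methyl (2Z)-3-[(diethoxyphosphoryl)oxy]-5-{(4aR,5S,8aS)-5-[(tert-butyldimethylsilyloxy)methyl]-2,5,8a-trimethyl-3,4,4a,5,6,7,8,8a-octahydronaphthalen-1-yl}pent-2-enoate
Product: 25 methyl (2E)-5-{(4aR,5S,8aS)-5-[(tert-butyldimethylsilyloxy)methyl]-2,5,8a-trimethyl-3,4,4a,5,6,7,8,8a-octahydronaphthalen-1-yl}-3-methylpent-2-enoate
Conditions: CuI, MeLi (2 equiv per Cu), Et2O, 0 °C; then 24, −78 → −45 °C; aq. NH4Cl
Reagents that add atoms: lithium dimethylcuprate, [Li+].C[Cu-]C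
Why: Cuprate substitution of the enol phosphate (addition–elimination with retention of geometry) places the C16 methyl cis to the ester and so should give the 13E enoate.

**Step 21**
Reactants: 25 methyl (2E)-5-{(4aR,5S,8aS)-5-[(tert-butyldimethylsilyloxy)methyl]-2,5,8a-trimethyl-3,4,4a,5,6,7,8,8a-octahydronaphthalen-1-yl}-3-methylpent-2-enoate
Product: 26 methyl (2E)-5-[(4aR,5S,8aS)-5-(hydroxymethyl)-2,5,8a-trimethyl-3,4,4a,5,6,7,8,8a-octahydronaphthalen-1-yl]-3-methylpent-2-enoate
Conditions: HF·pyridine, pyridine, THF, 0 → 23 °C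
Reagents that add atoms: none
Why: Fluoride-mediated desilylation under buffered conditions should free the neopentyl C19 alcohol without isomerising the tetrasubstituted olefin or the enoate.

**Step 22**
Reactants: 26 methyl (2E)-5-[(4aR,5S,8aS)-5-(hydroxymethyl)-2,5,8a-trimethyl-3,4,4a,5,6,7,8,8a-octahydronaphthalen-1-yl]-3-methylpent-2-enoate
Product: 27 methyl (2E)-5-[(4aR,5S,8aS)-5-(acetoxymethyl)-2,5,8a-trimethyl-3,4,4a,5,6,7,8,8a-octahydronaphthalen-1-yl]-3-methylpent-2-enoate (CNP0308505.1)
Conditions: Ac2O, pyridine, DMAP (cat.), CH2Cl2, 23 °C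
Reagents that add atoms: acetic anhydride, CC(=O)OC(C)=O
Why: DMAP-catalysed acetylation of the primary alcohol should give the target with all three stereocentres (4S,5R,10S in labdane numbering) and the 13E olefin in place.

**Compound list**
1 | 2-methylcyclohexanone (racemic) | CC1CCCCC1=O | starting material
2 | 2-methyl-1-(trimethylsilyloxy)cyclohex-1-ene | CC1=C(O[Si](C)(C)C)CCCC1 | intermediate
3 | (2R)-2-(hydroxymethyl)-2-methylcyclohexan-1-one | O=C1CCCC[C@]1(C)CO | intermediate
4 | (2R)-2-[(tert-butyldimethylsilyloxy)methyl]-2-methylcyclohexan-1-one | O=C1CCCC[C@]1(C)CO[Si](C)(C)C(C)(C)C | intermediate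
5 | (2R)-2-[(tert-butyldimethylsilyloxy)methyl]-2,6-dimethylcyclohexan-1-one, both C6 epimers | O=C1C(C)CCC[C@]1(C)CO[Si](C)(C)C(C)(C)C | intermediate
6 | (6R)-6-[(tert-butyldimethylsilyloxy)methyl]-2,6-dimethylcyclohex-1-en-1-yl trifluoromethanesulfonate | O=S(=O)(OC1=C(C)CCC[C@]1(C)CO[Si](C)(C)C(C)(C)C)C(F)(F)F | intermediate
7 | (6S)-6-[(tert-butyldimethylsilyloxy)methyl]-2,6-dimethylcyclohex-1-ene-1-carbaldehyde | O=CC1=C(C)CCC[C@]1(C)CO[Si](C)(C)C(C)(C)C | intermediate
8 | (1S)-1-{(6S)-6-[(tert-butyldimethylsilyloxy)methyl]-2,6-dimethylcyclohex-1-en-1-yl}but-3-en-1-ol | C=CC[C@H](O)C1=C(C)CCC[C@]1(C)CO[Si](C)(C)C(C)(C)C | intermediate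
9 | acryloyl chloride | C=CC(=O)Cl | starting material
10 | (1S)-1-{(6S)-6-[(tert-butyldimethylsilyloxy)methyl]-2,6-dimethylcyclohex-1-en-1-yl}but-3-en-1-yl prop-2-enoate | C=CC(=O)O[C@@H](CC=C)C1=C(C)CCC[C@]1(C)CO[Si](C)(C)C(C)(C)C | intermediate
11 | (6S)-6-{(6S)-6-[(tert-butyldimethylsilyloxy)methyl]-2,6-dimethylcyclohex-1-en-1-yl}-5,6-dihydro-2H-pyran-2-one | O=C1C=CC[C@H](O1)C2=C(C)CCC[C@]2(C)CO[Si](C)(C)C(C)(C)C | intermediate
12 | (4R,6S)-4-methyl-6-{(6S)-6-[(tert-butyldimethylsilyloxy)methyl]-2,6-dimethylcyclohex-1-en-1-yl}tetrahydro-2H-pyran-2-one (trans; key-step precursor) | O=C1C[C@H](C)C[C@H](O1)C2=C(C)CCC[C@]2(C)CO[Si](C)(C)C(C)(C)C | intermediate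
13 | (2S,4R)-6-(tert-butyldimethylsilyloxy)-4-methyl-2-{(6S)-6-[(tert-butyldimethylsilyloxy)methyl]-2,6-dimethylcyclohex-1-en-1-yl}-3,4-dihydro-2H-pyran (cyclic silyl ketene acetal) | CC(C)(C)[Si](C)(C)OC1=C[C@H](C)C[C@H](O1)C2=C(C)CCC[C@]2(C)CO[Si](C)(C)C(C)(C)C | intermediate
14 | tert-butyldimethylsilyl (1R,2R,5S,8aR)-5-[(tert-butyldimethylsilyloxy)methyl]-2,5,8a-trimethyl-1,2,3,5,6,7,8,8a-octahydronaphthalene-1-carboxylate | CC(C)(C)[Si](C)(C)OC(=O)[C@@H]1[C@H](C)CC=C2[C@@](C)(CO[Si](C)(C)C(C)(C)C)CCC[C@]12C | intermediate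
15 | (1R,2R,5S,8aR)-5-[(tert-butyldimethylsilyloxy)methyl]-2,5,8a-trimethyl-1,2,3,5,6,7,8,8a-octahydronaphthalene-1-carboxylic acid (C5=C6 olefin, 9α-CO2H, 8α-methyl, 10β-methyl, 4β-CH2OTBS; key-step product) | OC(=O)[C@@H]1[C@H](C)CC=C2[C@@](C)(CO[Si](C)(C)C(C)(C)C)CCC[C@]12C | intermediate
16 | methyl (1R,2R,5S,8aR)-5-[(tert-butyldimethylsilyloxy)methyl]-2,5,8a-trimethyl-1,2,3,5,6,7,8,8a-octahydronaphthalene-1-carboxylate | COC(=O)[C@@H]1[C@H](C)CC=C2[C@@](C)(CO[Si](C)(C)C(C)(C)C)CCC[C@]12C | intermediate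
17 | methyl (1R,2R,4aR,5S,8aS)-5-[(tert-butyldimethylsilyloxy)methyl]-2,5,8a-trimethyldecahydronaphthalene-1-carboxylate | COC(=O)[C@@H]1[C@H](C)CC[C@H]2[C@@](C)(CO[Si](C)(C)C(C)(C)C)CCC[C@]12C | intermediate
18 | methyl (1R,2R,4aS,5S,8aS)-1-bromo-5-[(tert-butyldimethylsilyloxy)methyl]-2,5,8a-trimethyldecahydronaphthalene-1-carboxylate | COC(=O)[C@@]1(Br)[C@H](C)CC[C@H]2[C@@](C)(CO[Si](C)(C)C(C)(C)C)CCC[C@]12C | intermediate
19 | methyl (4aR,5S,8aS)-5-[(tert-butyldimethylsilyloxy)methyl]-2,5,8a-trimethyl-3,4,4a,5,6,7,8,8a-octahydronaphthalene-1-carboxylate | COC(=O)C1=C(C)CC[C@H]2[C@@](C)(CO[Si](C)(C)C(C)(C)C)CCC[C@]12C | intermediate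
20 | {(4aR,5S,8aS)-5-[(tert-butyldimethylsilyloxy)methyl]-2,5,8a-trimethyl-3,4,4a,5,6,7,8,8a-octahydronaphthalen-1-yl}methanol | OCC1=C(C)CC[C@H]2[C@@](C)(CO[Si](C)(C)C(C)(C)C)CCC[C@]12C | intermediate
21 | (4aR,5S,8aS)-1-(bromomethyl)-5-[(tert-butyldimethylsilyloxy)methyl]-2,5,8a-trimethyl-3,4,4a,5,6,7,8,8a-octahydronaphthalene | BrCC1=C(C)CC[C@H]2[C@@](C)(CO[Si](C)(C)C(C)(C)C)CCC[C@]12C | intermediate
22 | methyl acetoacetate | COC(=O)CC(C)=O | starting material
23 | methyl 5-{(4aR,5S,8aS)-5-[(tert-butyldimethylsilyloxy)methyl]-2,5,8a-trimethyl-3,4,4a,5,6,7,8,8a-octahydronaphthalen-1-yl}-3-oxopentanoate | COC(=O)CC(=O)CCC1=C(C)CC[C@H]2[C@@](C)(CO[Si](C)(C)C(C)(C)C)CCC[C@]12C | intermediate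
24 | methyl (2Z)-3-[(diethoxyphosphoryl)oxy]-5-{(4aR,5S,8aS)-5-[(tert-butyldimethylsilyloxy)methyl]-2,5,8a-trimethyl-3,4,4a,5,6,7,8,8a-octahydronaphthalen-1-yl}pent-2-enoate | COC(=O)/C=C(\OP(=O)(OCC)OCC)CCC1=C(C)CC[C@H]2[C@@](C)(CO[Si](C)(C)C(C)(C)C)CCC[C@]12C | intermediate
25 | methyl (2E)-5-{(4aR,5S,8aS)-5-[(tert-butyldimethylsilyloxy)methyl]-2,5,8a-trimethyl-3,4,4a,5,6,7,8,8a-octahydronaphthalen-1-yl}-3-methylpent-2-enoate | COC(=O)/C=C(\C)CCC1=C(C)CC[C@H]2[C@@](C)(CO[Si](C)(C)C(C)(C)C)CCC[C@]12C | intermediate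
26 | methyl (2E)-5-[(4aR,5S,8aS)-5-(hydroxymethyl)-2,5,8a-trimethyl-3,4,4a,5,6,7,8,8a-octahydronaphthalen-1-yl]-3-methylpent-2-enoate | COC(=O)/C=C(\C)CCC1=C(C)CC[C@H]2[C@@](C)(CO)CCC[C@]12C | intermediate
27 | methyl (2E)-5-[(4aR,5S,8aS)-5-(acetoxymethyl)-2,5,8a-trimethyl-3,4,4a,5,6,7,8,8a-octahydronaphthalen-1-yl]-3-methylpent-2-enoate (CNP0308505.1) | COC(=O)/C=C(\C)CCC1=C(C)CC[C@H]2[C@@](C)(COC(C)=O)CCC[C@]12C | target

**Step count and risks**

Total step count: 22. Longest linear sequence: 22 steps (1 → 27; 9 and 22 are purchased).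

The three steps most likely to fail:

Step 11. The ketene acetal may not reach the boat at the tetrasubstituted olefin flanked by quaternary C4, and may be consumed by C-silylation or lactone self-condensation before it rearranges. The fallback sets out from enol triflate 6 and returns at enoate 19. Stille coupling of 6 with tributyl(vinyl)stannane (Pd(PPh3)4, LiCl, THF, 65 °C) should give the diene tert-butyl{[(1S)-2-ethenyl-1,3-dimethylcyclohex-2-en-1-yl]methoxy}dimethylsilane F1. A thermal Diels–Alder reaction of this diene with methyl but-2-ynoate (PhMe, sealed tube, 160 °C) forms C9–C10 and C7–C8 together and should give methyl (5S,8aS)-5-[(tert-butyldimethylsilyloxy)methyl]-2,5,8a-trimethyl-3,5,6,7,8,8a-hexahydronaphthalene-1-carboxylate F2. The ester carbon is expected to bond to the substituted diene terminus and the dienophile to arrive anti to the CH2OTBS group on C4, so C10 would then rest on C4 alone, without the C6 relay. Hydrogenation of the C5=C6 bond only (H2, Pd/C, EtOAc), from the α face, returns 19.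

Step 14. Bromine may be delivered to the β face of the enolate, which would leave no hydrogen antiperiplanar to bromine for the elimination of step 15. The fallback sets out from saturated ester 17 and returns at enoate 19. The same enolate (LDA, THF, −78 → 0 °C) is trapped with PhSeBr to give methyl (1S,2R,4aS,5S,8aS)-5-[(tert-butyldimethylsilyloxy)methyl]-2,5,8a-trimethyl-1-(phenylselanyl)decahydronaphthalene-1-carboxylate F3, the 9β-selenide. Oxidation (H2O2, pyridine, CH2Cl2, 0 → 23 °C) gives the selenoxide, which has the cis 8β-hydrogen needed for syn-elimination and should give 19.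

Step 13. Turnover may be slow or α-face delivery incomplete at an olefin flanked by two quaternary carbons. The fallback sets out from Δ5 ester 16 and returns at bromo ester 18. Equilibration with NaOMe in MeOH (65 °C) should move the ester to the equatorial 9β position, giving methyl (1S,2R,5S,8aR)-5-[(tert-butyldimethylsilyloxy)methyl]-2,5,8a-trimethyl-1,2,3,5,6,7,8,8a-octahydronaphthalene-1-carboxylate F4, which has no axial group on the α face. Heterogeneous hydrogenation (H2, 4 atm, Pd/C, EtOAc) from that face should then give methyl (1S,2R,4aR,5S,8aS)-5-[(tert-butyldimethylsilyloxy)methyl]-2,5,8a-trimethyldecahydronaphthalene-1-carboxylate F5. This C9 epimer of 17 forms the same ester enolate and is brominated under the conditions of step 14 to 18.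

**Further compounds**
F1 | step 11 | tert-butyl{[(1S)-2-ethenyl-1,3-dimethylcyclohex-2-en-1-yl]methoxy}dimethylsilane | C=CC1=C(C)CCC[C@]1(C)CO[Si](C)(C)C(C)(C)C
F2 | step 11 | methyl (5S,8aS)-5-[(tert-butyldimethylsilyloxy)methyl]-2,5,8a-trimethyl-3,5,6,7,8,8a-hexahydronaphthalene-1-carboxylate | COC(=O)C1=C(C)CC=C2[C@@](C)(CO[Si](C)(C)C(C)(C)C)CCC[C@]12C
F3 | step 14 | methyl (1S,2R,4aS,5S,8aS)-5-[(tert-butyldimethylsilyloxy)methyl]-2,5,8a-trimethyl-1-(phenylselanyl)decahydronaphthalene-1-carboxylate | COC(=O)[C@]1([Se]c2ccccc2)[C@H](C)CC[C@H]3[C@@](C)(CO[Si](C)(C)C(C)(C)C)CCC[C@]13C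
F4 | step 13 | methyl (1S,2R,5S,8aR)-5-[(tert-butyldimethylsilyloxy)methyl]-2,5,8a-trimethyl-1,2,3,5,6,7,8,8a-octahydronaphthalene-1-carboxylate | COC(=O)[C@H]1[C@H](C)CC=C2[C@@](C)(CO[Si](C)(C)C(C)(C)C)CCC[C@]12C
F5 | step 13 | methyl (1S,2R,4aR,5S,8aS)-5-[(tert-butyldimethylsilyloxy)methyl]-2,5,8a-trimethyldecahydronaphthalene-1-carboxylate | COC(=O)[C@H]1[C@H](C)CC[C@H]2[C@@](C)(CO[Si](C)(C)C(C)(C)C)CCC[C@]12C
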